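**Retrosynthetic overview**
1. The target is an endo,exo ("epi") 1,4-diaryl-tetrahydrofuro[3,4-c]furan (atoms C1, O2, C3, C3a, C4, O5, C6, C6a). Ring A (C1/O2/C3/C3a/C6a) carries the free guaiacyl group endo, and ring B (C4/O5/C6/C6a/C3a) carries the prenyloxyaryl group exo. The last operations are allyl-to-prenyl cross-metathesis and desilylation.
2. Key disconnection C1–aryl: an aryllithium from O-silylated 4-bromo-2-methoxyphenol adds to bicyclic γ-lactone 9 (ring A with C1 as the carbonyl), and the hemiketal is reduced in the same flask with Et3SiH/BF3·OEt2.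
3. Enabling feature: C1 bears both the aryl group and ring oxygen O2, so it is a latent lactone carbonyl. Rings A and B are cis-fused about C3a–C6a into a cup that leaves only the convex face of C1 open, so hydride capture of the aryl oxocarbenium ion places the aryl endo, a centre set kinetically.
4. Lactone 9 comes from (S)-paraconic acid 4: dianion aldol with aldehyde 5 (C3a–C4 bond, trans), LiBH4 reduction of the sacrificial paraconic lactone only, then acid. Ring A (as lactone) closes first, ring B second by benzylic SN1 etherification (aryl exo).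
5. (S)-Paraconic acid comes from methyl 4-oxobutanoate by organocatalytic α-hydroxymethylation, oxidation and lactonization. Its single stereocentre (C6a) relays to C3a, C4 and C1.

Key step: step 5

Assumption (chemistry): in step 1 the (R)-configured diarylprolinol silyl ether is taken to follow its usual steric-shielding model and to give the (S)-aldehyde 2; the carbinol centre made in step 2 is carried as an epimeric mixture (drawn without configuration) because step 3 re-sets it.

**Step 1**
Reactants: 1 methyl 4-oxobutanoate
Product: 4 (S)-paraconic acid, via hydroxymethyl aldehyde 2 (not isolated), via hydroxy acid monoester 3 (not isolated)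
Conditions: (R)-2-[diphenyl(trimethylsilyloxy)methyl]pyrrolidine (10 mol%), aq. HCHO, pH 7 phosphate buffer, toluene, rt; then NaClO2, H2O2, NaH2PO4, MeCN/H2O, 0 °C; then TsOH·H2O (cat.), toluene, 60 °C
Reagents that add atoms: formaldehyde (C=O); sodium chlorite ([Na+].[O-]Cl=O)
Why: Enamine-catalysed cross-aldol (α-hydroxymethylation) with formaldehyde should set the future C6a by shielding of one enamine face, and immediate chlorite (Pinnick-type) oxidation followed by acid lactonization of the γ-hydroxy ester fixes the labile α-formyl centre as the lactone acid.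

**Step 2**
Reactants: 4 (S)-paraconic acid; 5 4-(allyloxy)-3-methoxybenzaldehyde
Product: 6 trans aldol adduct (hydroxy lactone acid; both carbinol epimers)
Conditions: LiN(SiMe3)2 (2.2 equiv), THF, −78 °C; then 5, −78 °C; 1 M HCl quench at −78 °C
Reagents that add atoms: none
Why: Aldol addition of the lactone enolate within the carboxylate–enolate dianion (the carboxylate keeps the neighbouring C–H non-acidic and so prevents E1cB ring opening) should take the aldehyde anti to the carboxylate, which sets the future C3a trans to the carboxyl group.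

**Step 3**
Reactants: 6 trans aldol adduct
Product: 9 bicyclic lactone (aryl exo), via triol acid 7 (not isolated), via lactone diol 8 (not isolated)
Conditions: LiBH4, THF, 0 °C → rt; then 1 M HCl (pH 2), rt; then CSA (10 mol%), 4 Å MS, CH2Cl2, 0 °C → rt
Reagents that add atoms: none
Why: LiBH4 reduces the lactone but not the lithium carboxylate, the freed γ-hydroxy acid lactonizes onto the primary hydroxyl (ring A), and CSA ionizes the electron-rich benzylic alcohol so that the cis hydroxymethyl group captures the cation (SN1 etherification, 5-exo) with the aryl on the convex face, which sets C4 whatever the carbinol configuration was; a lactone formed onto the benzylic hydroxyl instead should re-ionize at the same carbon and converge on 9.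

**Step 4**
Reactants: 10 4-bromo-2-methoxyphenol
Product: 11 (4-bromo-2-methoxyphenoxy)(tert-butyl)dimethylsilane
Conditions: t-BuMe2SiCl, imidazole, DMF, rt
Reagents that add atoms: tert-butyldimethylsilyl chloride (CC(C)(C)[Si](C)(C)Cl)
Why: Standard silylation of the phenol masks the acidic proton for the lithiation and lowers the donor strength of the para oxygen during the later Lewis-acid step.

**Step 5**
Reactants: 11 (4-bromo-2-methoxyphenoxy)(tert-butyl)dimethylsilane; 9 bicyclic lactone
Product: 14 endo,exo-diaryl furofuran (O-silyl, O-allyl), via aryllithium 12 (not isolated), via hemiketal 13 (not isolated)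
Conditions: n-BuLi, THF/toluene, −78 °C; then 9, −78 °C; then Et3SiH, BF3·OEt2, CH2Cl2, −78 → −40 °C; cold Et3N/NaHCO3 quench
Reagents that add atoms: none
Why: Bromine–lithium exchange gives aryllithium 12, which adds once to the only carbonyl of 9 (C1) to give the lithium salt of hemiketal 13, stable at −78 °C; BF3 then ionizes the C1–O(Li) bond to the five-membered, aryl-conjugated oxocarbenium ion (O2=C1), which takes hydride from Et3SiH. The closest known reaction type is aryllithium addition to a lactone followed by silane/Lewis-acid reduction of the lactol, as used for C-aryl glycosides and for turning monoaryl furofuranones into endo,exo-furofurans. No ring is closed here: ring A is carried over from the γ-lactone and only C1 changes from carbonyl to the aryl-bearing ether carbon. The new stereocentre C1 is controlled by the cis-fused cup of rings A and B: ring B (C6, O5) blocks the concave face, hydride enters on the convex face syn to H6a, and the aryl group ends endo (1S), cis to C6. The step needs mono-addition, convex-face hydride delivery and ionization of the hemiketal only; these are secured by the tetrahedral lithium hemiketalate at low temperature, by the bicyclic shape (C6a cannot epimerize because only the cis-fused lactone can exist), and by the much easier ionization of the hemiketal carbon (stabilized by O2 and aryl) compared with the benzylic ether C–O bonds at C4 and C1 at −78 °C, with the silyl and allyl aryl ethers inert under these conditions.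

**Step 6**
Reactants: 14 endo,exo-diaryl furofuran (O-silyl, O-allyl)
Product: 15 endo,exo-diaryl furofuran (O-silyl, O-prenyl)
Conditions: second-generation Grubbs catalyst RuCl2(=CHPh)(PCy3)(H2IMes) (5 mol%), 2-methyl-2-butene/CH2Cl2, 40 °C
Reagents that add atoms: 2-methyl-2-butene (CC=C(C)C)
Why: Olefin cross-metathesis with the trisubstituted partner in large excess should convert the terminal allyl ether into the prenyl ether with loss of propene, and it touches no stereocentre because no other alkene is present.

**Step 7**
Reactants: 15 endo,exo-diaryl furofuran (O-silyl, O-prenyl)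
Product: 16 target
Conditions: Bu4NF, AcOH, THF, 0 °C
Reagents that add atoms: none
Why: Fluoride-mediated cleavage of the aryl silyl ether, buffered with acetic acid, should free the phenol without exposing the para-hydroxybenzylic ether at C1 to strong base (quinone methide formation) or to acid (epimerization).

**Compound list**
1 | methyl 4-oxobutanoate | COC(=O)CCC=O | starting material
2 | methyl (3S)-3-formyl-4-hydroxybutanoate | COC(=O)C[C@H](C=O)CO | intermediate (not isolated)
3 | (2S)-2-(hydroxymethyl)-4-methoxy-4-oxobutanoic acid | COC(=O)C[C@H](C(=O)O)CO | intermediate (not isolated)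
4 | (S)-paraconic acid, (3S)-5-oxotetrahydrofuran-3-carboxylic acid | O=C1C[C@H](C(=O)O)CO1 | intermediate
5 | 4-(allyloxy)-3-methoxybenzaldehyde | C=CCOc1ccc(C=O)cc1OC | starting material
6 | (3S,4R)-4-{[4-(allyloxy)-3-methoxyphenyl](hydroxy)methyl}-5-oxotetrahydrofuran-3-carboxylic acid (both carbinol epimers) | O=C1[C@@H](C(O)c2ccc(OCC=C)c(OC)c2)[C@H](C(=O)O)CO1 | intermediate
7 | (2S,3S)-4-[4-(allyloxy)-3-methoxyphenyl]-4-hydroxy-2,3-bis(hydroxymethyl)butanoic acid (both carbinol epimers) | OC[C@@H](C(O)c1ccc(OCC=C)c(OC)c1)[C@H](C(=O)O)CO | intermediate (not isolated)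
8 | (3S,4S)-4-{[4-(allyloxy)-3-methoxyphenyl](hydroxy)methyl}-3-(hydroxymethyl)dihydrofuran-2(3H)-one (both carbinol epimers) | O=C1OC[C@@H](C(O)c2ccc(OCC=C)c(OC)c2)[C@H]1CO | intermediate (not isolated)
9 | (3aS,4R,6aS)-4-[4-(allyloxy)-3-methoxyphenyl]tetrahydro-1H,3H-furo[3,4-c]furan-1-one | O=C1OC[C@@H]2[C@H]1CO[C@H]2c1ccc(OCC=C)c(OC)c1 | intermediate
10 | 4-bromo-2-methoxyphenol | COc1cc(Br)ccc1O | starting material
11 | (4-bromo-2-methoxyphenoxy)(tert-butyl)dimethylsilane | COc1cc(Br)ccc1O[Si](C)(C)C(C)(C)C | intermediate
12 | {4-[(tert-butyldimethylsilyl)oxy]-3-methoxyphenyl}lithium | [Li]c1ccc(O[Si](C)(C)C(C)(C)C)c(OC)c1 | intermediate (not isolated)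
13 | (3aS,4R,6aS)-4-[4-(allyloxy)-3-methoxyphenyl]-1-{4-[(tert-butyldimethylsilyl)oxy]-3-methoxyphenyl}tetrahydro-1H,3H-furo[3,4-c]furan-1-ol (hemiketal, C1 undefined, present as its lithium alkoxide) | COc1cc(C2(O)OC[C@@H]3[C@H]2CO[C@H]3c2ccc(OCC=C)c(OC)c2)ccc1O[Si](C)(C)C(C)(C)C | intermediate (not isolated)
14 | tert-butyl(2-methoxy-4-{(1S,3aS,4R,6aS)-4-[3-methoxy-4-(prop-2-en-1-yloxy)phenyl]tetrahydro-1H,3H-furo[3,4-c]furan-1-yl}phenoxy)dimethylsilane | COc1cc([C@H]2OC[C@@H]3[C@H]2CO[C@H]3c2ccc(OCC=C)c(OC)c2)ccc1O[Si](C)(C)C(C)(C)C | intermediate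
15 | tert-butyl(2-methoxy-4-{(1S,3aS,4R,6aS)-4-{3-methoxy-4-[(3-methylbut-2-en-1-yl)oxy]phenyl}tetrahydro-1H,3H-furo[3,4-c]furan-1-yl}phenoxy)dimethylsilane | COc1cc([C@H]2OC[C@@H]3[C@H]2CO[C@H]3c2ccc(OCC=C(C)C)c(OC)c2)ccc1O[Si](C)(C)C(C)(C)C | intermediate
16 | 2-methoxy-4-{(1S,3aS,4R,6aS)-4-{3-methoxy-4-[(3-methylbut-2-en-1-yl)oxy]phenyl}tetrahydro-1H,3H-furo[3,4-c]furan-1-yl}phenol | COc1cc([C@H]2OC[C@@H]3[C@H]2CO[C@H]3c2ccc(OCC=C(C)C)c(OC)c2)ccc1O | target

**Step count and risks**
Total step count: 7. Longest linear sequence: 6 steps (1, 2, 3, 5, 6, 7); step 4 is a one-step side branch.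

Steps most likely to fail:

1. Step 5 (key step). What may go wrong: after the intended hydride capture, continued Lewis-acid ionization of the two electron-rich benzylic C–O bonds, leading to ring-opening over-reduction or to epimerization at C1; also a second aryl addition if the hemiketalate opens to the ketone before the quench. Fallback: it sets out from 13, here quenched with aqueous NH4Cl and isolated (mainly as the open hydroxy ketone). Reagent-controlled CBS reduction with 2-methyl-CBS-oxazaborolidine (the required enantiomer, found in a two-run screen) and catecholborane (toluene, −78 °C; catecholborane so that the allyl ether is not hydroborated) should give the (S)-carbinol diol F1. Mitsunobu cyclodehydration (PPh3, DIAD, THF, 0 °C) then activates the primary hydroxyl, and the benzylic hydroxyl closes ring A by SN2 at C3 with retention at C1. The fallback comes back to the route at 14 without any Lewis acid.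

2. Step 3. What may go wrong: partial reduction of the carboxylate through an acyloxyborohydride, or diversion of the hydroxy acid into the γ-lactone on the benzylic hydroxyl with sluggish re-ionization, or elimination of the benzylic cation to a styrene. Fallback: it sets out from 6. Silylation (t-BuMe2SiOSO2CF3, 2,6-lutidine, CH2Cl2) gives the bis-silyl derivative F2, whose silyl ester is cleaved (K2CO3, MeOH/H2O) to the silyl ether acid F3. LiBH4 reduction gives the diol acid F4, in which only the primary hydroxyl can lactonize, so acidification gives the silyloxy lactone F5. BF3·OEt2 (CH2Cl2, −78 → −20 °C) then ionizes the benzylic silyl ether, and the cis hydroxymethyl group closes ring B. The fallback comes back to the route at 9.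

3. Step 2. What may go wrong: retro-aldol cleavage of the dilithium aldolate before the quench, or loss of trans selectivity through carboxylate-directed delivery of the aldehyde. Fallback: it sets out from 4. Double silylation (LiN(SiMe3)2, Me3SiCl, THF, −78 °C) gives the bis-silyl ketene acetal F6. A Mukaiyama aldol addition to 5 (BF3·OEt2, CH2Cl2, −78 °C; open transition state, anti to the ring substituent) followed by aqueous acidic work-up comes back to the route at 6.

**Further compounds**
F1 | step 5 | (S)-{4-[(tert-butyldimethylsilyl)oxy]-3-methoxyphenyl}{(3S,4S,5R)-4-(hydroxymethyl)-5-[3-methoxy-4-(prop-2-en-1-yloxy)phenyl]oxolan-3-yl}methanol | COc1cc([C@@H](O)[C@@H]2CO[C@@H](c3ccc(OCC=C)c(OC)c3)[C@@H]2CO)ccc1O[Si](C)(C)C(C)(C)C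
F2 | step 3 | tert-butyldimethylsilyl (3S,4R)-4-{[4-(allyloxy)-3-methoxyphenyl][(tert-butyldimethylsilyl)oxy]methyl}-5-oxotetrahydrofuran-3-carboxylate | O=C1[C@@H](C(O[Si](C)(C)C(C)(C)C)c2ccc(OCC=C)c(OC)c2)[C@H](C(=O)O[Si](C)(C)C(C)(C)C)CO1
F3 | step 3 | (3S,4R)-4-{[4-(allyloxy)-3-methoxyphenyl][(tert-butyldimethylsilyl)oxy]methyl}-5-oxotetrahydrofuran-3-carboxylic acid | O=C1[C@@H](C(O[Si](C)(C)C(C)(C)C)c2ccc(OCC=C)c(OC)c2)[C@H](C(=O)O)CO1
F4 | step 3 | (2S,3S)-4-[4-(allyloxy)-3-methoxyphenyl]-4-[(tert-butyldimethylsilyl)oxy]-2,3-bis(hydroxymethyl)butanoic acid | OC[C@@H](C(O[Si](C)(C)C(C)(C)C)c1ccc(OCC=C)c(OC)c1)[C@H](C(=O)O)CO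
F5 | step 3 | (3S,4S)-4-{[4-(allyloxy)-3-methoxyphenyl][(tert-butyldimethylsilyl)oxy]methyl}-3-(hydroxymethyl)dihydrofuran-2(3H)-one | O=C1OC[C@@H](C(O[Si](C)(C)C(C)(C)C)c2ccc(OCC=C)c(OC)c2)[C@H]1CO
F6 | step 2 | trimethylsilyl (3S)-5-[(trimethylsilyl)oxy]-2,3-dihydrofuran-3-carboxylate | C[Si](C)(C)OC1=C[C@H](C(=O)O[Si](C)(C)C)CO1
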